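I start from the leftover, the fraction of the charge that has not become target.

| flask | starting material | reagent | second substrate | remark | time |
|---|---|---|---|---|---|
| ochre | 0.050 M (fed, over 12 min) | 3 equiv | 0.50 equiv | run made earlier; the fed solution adds 1.0 times the starting volume |  |
| blue | 0.050 M (fed, over 12 min) | 3 equiv | 0.75 equiv | run made earlier; the fed solution adds 1.0 times the starting volume |  |
| dusk | 0.050 M (fed, over 12 min) | 3.00 equiv | 1.00 equiv | the fed solution adds 1.0 times the starting volume | 12 min |
| midnight | 0.050 M | 3.00 equiv | 1.00 equiv | everything together at the start, the whole solution of starting material included, so that from the start the volume is larger by 1.0 times the starting volume | 3.0 min |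

| run | time / min | target / % | starting material / % |
|---|---|---|---|
| ochre | 2.00 | 1.2 | 13.1 |
| ochre | 4.00 | 2.3 | 24.9 |
| ochre | 6.00 | 6.1 | 35.9 |
| ochre | 8.00 | 9.1 | 45.9 |
| ochre | 10.0 | 11.7 | 55.7 |
| ochre | 12.0 | 15.7 | 66.3 |
| blue | 1.00 | 0.1 | 7.1 |
| blue | 1.50 | 0.4 | 9.8 |
| blue | 2.50 | 1.1 | 16.0 |
| blue | 4.00 | 2.5 | 24.4 |
| blue | 8.00 | 9.0 | 45.7 |
| blue | 12.0 | 15.0 | 66.3 |

(standard deviation of a reading: 0.3 percentage points)

- charges are per starting volume, the dose included; the dosed solution carries all of it
- percentages count the whole charge, also what has not yet gone in

- which one finishes higher in amount of target, in percent of the starting material charged ("neither" within 2 percentage points) (dusk / midnight / neither)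
- amount of target at the end, in percent of the starting material charged, dusk
- amount of target at the end, in percent of the starting material charged, midnight

In the ochre run at 8.00 min, 66.7% of the charge has been fed, yet 45.9% is found as starting material and 9.1% as target. A share is missing, and it stands to the found starting material as 0.254. The blue run at 4.00 min gives 0.264, so I treat the found and missing parts as one pool with a steady split.

The first setting is second substrate. By hand it might take reagent away, but from ochre to blue the target at 12.0 min goes from 15.7% to 15.0%, so for dusk I take the mean, 15.3%.

The second setting is the way of adding. By hand, adding at once exposes the whole charge from the start, but at the doubled volume, which thins the reagent. Between 4.00 min and 8.00 min in the ochre run, target forms at a rate per unit of found starting material that, scaled to the doubled volume, is 0.0360 min⁻¹. Reagent is in excess, so this is a pseudo-first-order constant. Multiplied by the found part of the pool, it gives my pool constant, the fraction of the pool lost to target per minute, 0.0287 min⁻¹.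

The third setting is time. In midnight's 3.0 min, the fraction left is exp(−constant × time), 91.7%, so I expect 8.25% of target, less than dusk.

The forecast names dusk, with 15.3% (14.3% to 16.3%) for dusk and 2.7% (1.5% to 5%) for midnight, below my figure, holding that “an intermediate is likely”.

The flask gives 15.4% for dusk and 7.94% for midnight, so dusk finishes higher.

    starting material + reagent → target (k = 0.00792 L mol⁻¹ s⁻¹)
    second substrate + reagent → second product (k = 0.00165 L mol⁻¹ s⁻¹)
    starting material + second substrate → cross product (k = 7.89 × 10⁻⁴ L mol⁻¹ s⁻¹)
    starting material ⇌ dormant form (K = 0.256, k = 0.00753 s⁻¹)
    target → over-reaction product (k = 4.51 × 10⁻⁴ s⁻¹)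

The missing share is the dormant form, and midnight's pool stands at 91.4% against my 91.7%. Part of midnight's deficit is its short time: read at dusk's 12 min, midnight reaches 23.0%, and read at 30.0 min, it reaches 33.0%, instead of 7.94%.

A neighbour of dusk, charged with 0.12 M at the same equivalents, multiplies my constant by 2.40, to 0.0689 min⁻¹. This neighbour is fed steadily, so its portions stand in the flask for any time up to 12 min, and the fraction left is the exponential averaged over those exposures; with my constant taken at the doubled volume throughout, the neighbour should keep 68.0% in its pool. It keeps 65.9%, with target at 29.1%.

The numbers in the tables were computed on assumed constants; the scatter is artificial.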